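Compound numbers are those of the steps and the compound list below.

## Analysis of the target

Target 23 is a dihydrochalcone. Ring A is a 2',4'-dihydroxyphenyl ketone, and a C(=O)–CH2–CH2 chain joins it to C6 of a 2,2-dimethyl-2H-chromene (ring B with its fused pyran ring). Ring B is substituted at five contiguous positions: C4a (pyran carbon), C8a (pyran oxygen), C8 (free hydroxyl), C7 (3-methylbut-2-enyl) and C6 (the chain); only C5 carries hydrogen. There is no stereocentre and no configurational double bond, so the synthesis is a problem of regiochemistry and functional-group tolerance only. The sensitive groups are the styrenic C3=C4 alkene of the chromene, the prenyl alkene that sits ortho to the C8 phenol and closes onto O8 under acid, and three oxidisable phenols. Catalytic hydrogenation, strong Lewis or Brønsted acids and electrophilic oxidants are therefore excluded once these groups are in place. The difficult bond is the aryl–carbonyl bond on electron-rich ring A, which must be formed at one defined carbon without the acids of a Friedel–Crafts acylation or a thermal Fries reaction. The strategy rests on the fact that the carbonyl carbon is bonded to C1' of ring A, directly ortho to the C2' hydroxyl. The acyl group can therefore be carried as an ester on O2' and moved to C1' by an anionic 1,3-shift, with a bromine atom at C1' marking where it must land.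

## Retrosynthetic reasoning

**23 to 22.** The last operation should only uncover phenols. In 22 the oxygens at C4' and C8 are methoxymethyl acetals; O2' is free because the key step liberates it and the ketone holds it in a hydrogen bond. Acetals are chosen because they survive carbanions, hydride, hydroxide and an alkyllithium, and are removed by mild protic acid at room temperature.

**22 to 19 (key disconnection).** The C1'–C(=O) bond is cut. Cutting it to an acyl cation and a free arene would require acid and would raise a 2',4' versus 2',6' question. Instead the acyl group is returned to O2' as an aryl ester and C1' receives bromine, which gives 19. In the forward direction bromine–lithium exchange gives aryllithium 20, the acyl group migrates from oxygen to carbon, and phenoxide 21 results. The gain is regiochemistry fixed by construction, very cold and non-acidic conditions that leave the prenyl and chromene groups alone, and a precursor that is an ordinary ester.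

**19 to 16 and 18.** The ester C(=O)–O bond is cut. This divides the molecule into acid 16, which carries all of ring B, and the small bromophenol 18. The forward reaction is a carbodiimide esterification under neutral conditions.

**18 to 17.** The O–CH2 bond of the acetal is cut. Diol 17 already has bromine ortho to one hydroxyl and para to the other, so the forward step only has to acetalise the less hindered hydroxyl para to bromine.

**16 to 14, 13, and then 10 and 11.** The chain is traced to the C=C bond of enoate 13, formed from aldehyde 10 and phosphonate 11 through carbanion 12. The cut is placed there because the ring-B chemistry delivers the carbon on C6 at the aldehyde level, and a formyl group is inert in the thermal steps. The forward sequence is olefination, a 1,4-reduction that must spare the chromene and prenyl alkenes, and ester hydrolysis through carboxylate 15.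

**10 to 9.** The O8 acetal is removed retrosynthetically. It is installed as soon as the C8 phenol has served as the anchor for the prenyl group.

**9 to 7 (through 8), then 6, then 5 and 2.** The C7–CH2 bond of the prenyl group is cut as a [3,3] shift from O8. Direct C-prenylation of a phenol would be acidic and unselective between C5, C7 and oxygen, whereas the sigmatropic shift can only deliver to an ortho carbon, and C8a is blocked. The tertiary allyl ether 7 comes from alkyne 6 by semihydrogenation, and 6 comes from phenol 5 and chloride 2.

**5 to 3 (through 4), then 1 and 2.** The pyran ring is opened at the C4–C4a and O1–C2 bonds, which leads to aryl propargyl ether 3. In the forward direction 3 rearranges to allenylphenol 4, which closes to the chromene. C5 of 1 is the only free position ortho to O4, so the ring fusion is fixed. Ether 3 comes from 1 and 2 by alkylation of the more acidic O4; reagent 2 thus serves twice.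

## Alternatives that were turned down

**Alternative 1: ring A built by cycloaddition.** The disconnection cuts C1'–C2' and C5'–C6' of ring A. The forward key step is a [4+2] addition of the doubly silylated diene 1-methoxy-1,3-bis(trimethylsilyloxy)buta-1,3-diene A3 to the terminal ynone 5-[8-(tert-butyldimethylsilyloxy)-2,2-dimethyl-7-(3-methylbut-2-enyl)-2H-chromen-6-yl]pent-1-yn-3-one A2. Loss of the methoxy group and desilylation would then give 3-[8-(tert-butyldimethylsilyloxy)-2,2-dimethyl-7-(3-methylbut-2-enyl)-2H-chromen-6-yl]-1-(2,4-dihydroxyphenyl)propan-1-one A1.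
- For it: the polarity match of diene and ynone places both ring-A hydroxyls unambiguously. Ring A arrives unprotected. No resorcinol has to be differentiated, and on that point it is stronger than the chosen route, whose step 10 depends on a selective mono-protection.
- Against it: A2 is a reactive Michael acceptor that needs two steps from the acid stage. A3 is hydrolytically fragile. A stepwise conjugate addition that stops before ring closure would give open-chain material. Aromatisation by loss of the alkoxy group is normally driven by acid, which is what the prenyl and chromene groups tolerate least. A1 still needs a desilylation.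
- Comparison: the step count from the common aldehyde is about the same. The chosen route takes the arene with both oxygens already in place from a commercial compound and forms one bond intramolecularly, where this alternative builds two bonds and a ring.

**Alternative 2: hydroacylation of a vinyl chromene.** The disconnection cuts the C(=O)–Cα bond. The forward key step adds the formyl C–H of 4-(tert-butyldimethylsilyloxy)-2-hydroxybenzaldehyde A6 across the vinyl group of tert-butyl{[6-ethenyl-2,2-dimethyl-7-(3-methylbut-2-enyl)-2H-chromen-8-yl]oxy}dimethylsilane A5 with a rhodium–bisphosphine catalyst (monovalent rhodium) and a carboxylate base. The product would be 3-[8-(tert-butyldimethylsilyloxy)-2,2-dimethyl-7-(3-methylbut-2-enyl)-2H-chromen-6-yl]-1-[4-(tert-butyldimethylsilyloxy)-2-hydroxyphenyl]propan-1-one A4.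
- For it: it is the most convergent and atom-economic option. The 2'-hydroxyl that the target needs is the group that chelates rhodium and suppresses decarbonylation. A5 is two steps from aldehyde 9, so the route would be about three steps shorter than the chosen one; on step economy it is clearly stronger.
- Against it: insertion of a styrene into the rhodium hydride tends to place the metal on the benzylic carbon, which leads to the branched ketone, so the linear outcome depends on the ligand and not on the substrate. The substrate also offers two further alkenes to a metal hydride, so isomerisation of the prenyl double bond and competing coordination are possible.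
- Comparison: the chosen route is longer, but both ends of its new bond are fixed by the substrate, so neither a branched nor an isomerised product can form, and no transition-metal hydride meets the three alkenes.

**Alternative 3: prenyl group delivered last.** The disconnection cuts the C7–CH2 bond at the end of the synthesis. The forward key step heats 1-[2,4-bis(methoxymethoxy)phenyl]-3-[2,2-dimethyl-8-(2-methylbut-3-en-2-yloxy)-2H-chromen-6-yl]propan-1-one A8 so that a [3,3] shift gives 1-[2,4-bis(methoxymethoxy)phenyl]-3-[8-hydroxy-2,2-dimethyl-7-(3-methylbut-2-enyl)-2H-chromen-6-yl]propan-1-one A7.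
- For it: the acid-sensitive prenyl group is absent during all chain-building and ketone-forming steps. The step is thermal and neutral, and C7 is the only ortho position open to O8. On the sigmatropic step itself it is as sound as the chosen route, which uses the same reaction in step 5.
- Against it: the same bond is formed in the chosen route on a small aldehyde, where failure costs little. Here the whole skeleton is exposed to a reaction whose known competitor is loss of the tertiary allyl group as a diene. The tertiary ether would also have to be installed late, by alkylation and semihydrogenation in the presence of the ketone. The strategy does not say how the aryl ketone is made, and A7 still needs acid to remove its acetals with the prenyl group present.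
- Comparison: the chosen strategy uses the shift early and spends its key step on the aryl–carbonyl bond, which is the harder bond.

Key step: step 12

Assumption: 23 has no stereocentre; the E geometry of 13 is the only stereochemical element on the route and is removed in step 8. Compounds 1, 2, 11 and 17 are taken as commercially available.

## Route

Step 1
Reactants: 1 3,4-dihydroxybenzaldehyde (protocatechualdehyde); 2 3-chloro-3-methylbut-1-yne
Product: 3 3-hydroxy-4-(2-methylbut-3-yn-2-yloxy)benzaldehyde
Conditions: 2 (1.3 equiv), K2CO3 (1.0 equiv), KI (0.2 equiv), CuI (2 mol%), DMF, 45 °C, Ar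
Reagents that add atoms: none
Why: Copper-assisted Williamson-type O-propargylation; one equivalent of carbonate ionises only the 4-OH, which is para to the formyl group and the more acidic of the two, and this phenoxide captures the tertiary propargylic electrophile formed from 2 through its copper acetylide. The 3-OH stays protonated, so O4 should be etherified selectively.

Step 2
Reactants: 3 3-hydroxy-4-(2-methylbut-3-yn-2-yloxy)benzaldehyde
Product: 5 8-hydroxy-2,2-dimethyl-2H-chromene-6-carbaldehyde, via allenylphenol 4 (not isolated)
Conditions: 1,2-dichlorobenzene, 170 °C, Ar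
Reagents that add atoms: none
Why: Aryl propargyl ether Claisen rearrangement to C5, the only free position ortho to O4, gives allenylphenol 4 after enolisation; a 1,5-hydrogen shift to the ortho-quinone methide and an oxa-6π electrocyclisation then close the pyran ring. A neutral solvent is used so that the free 3-OH does not add to the alkyne.

Step 3
Reactants: 5 8-hydroxy-2,2-dimethyl-2H-chromene-6-carbaldehyde; 2 3-chloro-3-methylbut-1-yne
Product: 6 2,2-dimethyl-8-(2-methylbut-3-yn-2-yloxy)-2H-chromene-6-carbaldehyde
Conditions: 2 (2 equiv), K2CO3 (2 equiv), KI (0.2 equiv), CuI (2 mol%), DMF, 60 °C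
Reagents that add atoms: none
Why: The same copper-assisted O-propargylation (Williamson type), now on the single remaining phenol, so no site selectivity is needed; the non-enolisable aldehyde and the chromene are inert to carbonate.

Step 4
Reactants: 6 2,2-dimethyl-8-(2-methylbut-3-yn-2-yloxy)-2H-chromene-6-carbaldehyde
Product: 7 2,2-dimethyl-8-(2-methylbut-3-en-2-yloxy)-2H-chromene-6-carbaldehyde
Conditions: H2 (1 atm), Pd/CaCO3 poisoned with Pb(OAc)2 (Lindlar catalyst), quinoline, EtOAc, rt, stopped after one equivalent of H2
Reagents that add atoms: none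
Why: Lindlar semihydrogenation; the poisoned palladium surface reduces the terminal alkyne much faster than the hindered cis-disubstituted chromene alkene or the aryl aldehyde.

Step 5
Reactants: 7 2,2-dimethyl-8-(2-methylbut-3-en-2-yloxy)-2H-chromene-6-carbaldehyde
Product: 9 8-hydroxy-2,2-dimethyl-7-(3-methylbut-2-enyl)-2H-chromene-6-carbaldehyde, via cyclohexadienone 8 (not isolated)
Conditions: PhNEt2, 130 °C, Ar
Reagents that add atoms: none
Why: Aromatic Claisen rearrangement; the [3,3] shift inverts the tertiary allyl unit and bonds its CH2 terminus to C7, the only position ortho to O8 that carries hydrogen, and enolisation of dienone 8 restores the arene with the prenyl group at C7 and a free 8-OH. The amine solvent buffers traces of acid that would ionise the tertiary ether.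

Step 6
Reactants: 9 8-hydroxy-2,2-dimethyl-7-(3-methylbut-2-enyl)-2H-chromene-6-carbaldehyde
Product: 10 8-(methoxymethoxy)-2,2-dimethyl-7-(3-methylbut-2-enyl)-2H-chromene-6-carbaldehyde
Conditions: MOMCl (1.5 equiv), K2CO3 (2 equiv), DMF, 0 °C to rt
Reagents that add atoms: chloromethyl methyl ether (MOMCl), COCCl
Why: O-Alkylation of the phenoxide with the reactive chloromethyl ether (acetal protection); the methoxymethyl ether tolerates the carbanion, hydride, hydroxide and organolithium reagents used later.

Step 7
Reactants: 10 8-(methoxymethoxy)-2,2-dimethyl-7-(3-methylbut-2-enyl)-2H-chromene-6-carbaldehyde; 11 triethyl phosphonoacetate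
Product: 13 ethyl (E)-3-[8-(methoxymethoxy)-2,2-dimethyl-7-(3-methylbut-2-enyl)-2H-chromen-6-yl]prop-2-enoate, via sodium phosphonate carbanion 12 (not isolated)
Conditions: 11, NaH, THF, 0 °C; then 10, 0 °C to rt
Reagents that add atoms: sodium hydride, [Na+].[H-] (sodium of 12 only)
Why: Horner–Wadsworth–Emmons olefination; the stabilised carbanion 12 adds to the aryl aldehyde and the oxaphosphetane collapses to the E-enoate. The alkene geometry does not matter because the double bond is reduced in step 8.

Step 8
Reactants: 13 ethyl (E)-3-[8-(methoxymethoxy)-2,2-dimethyl-7-(3-methylbut-2-enyl)-2H-chromen-6-yl]prop-2-enoate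
Product: 14 ethyl 3-[8-(methoxymethoxy)-2,2-dimethyl-7-(3-methylbut-2-enyl)-2H-chromen-6-yl]propanoate
Conditions: Cu(OAc)2·H2O (2 mol%), 1,2-bis(diphenylphosphino)benzene (2 mol%), (EtO)2MeSiH (1.5 equiv), t-BuOH (1.5 equiv), toluene, rt
Reagents that add atoms: none
Why: Copper hydride conjugate reduction; the phosphine-ligated hydride of monovalent copper adds 1,4 to the polarised enoate only, t-BuOH protonates the copper enolate and the silane regenerates the hydride. The unpolarised chromene and prenyl alkenes should be left untouched, which catalytic hydrogenation could not guarantee.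

Step 9
Reactants: 14 ethyl 3-[8-(methoxymethoxy)-2,2-dimethyl-7-(3-methylbut-2-enyl)-2H-chromen-6-yl]propanoate
Product: 16 3-[8-(methoxymethoxy)-2,2-dimethyl-7-(3-methylbut-2-enyl)-2H-chromen-6-yl]propanoic acid, via lithium carboxylate 15 (not isolated)
Conditions: LiOH·H2O, THF/MeOH/H2O, rt; then 0.5 M HCl (aq), 0 °C, to pH 3–4
Reagents that add atoms: lithium hydroxide, [Li+].[OH-] (its oxygen ends in the carboxyl group of 16, its lithium in 15)
Why: Saponification of an unhindered ethyl ester by acyl–oxygen cleavage; the acetal, chromene and prenyl groups are stable to base, and brief cold acidification to pH 3–4 is too mild to cleave the methoxymethyl ether.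

Step 10
Reactants: 17 4-bromoresorcinol (4-bromobenzene-1,3-diol)
Product: 18 2-bromo-5-(methoxymethoxy)phenol
Conditions: MOMCl (0.95 equiv), K2CO3 (1.0 equiv), acetone, 0 °C to rt
Reagents that add atoms: chloromethyl methyl ether (MOMCl), COCCl
Why: Mono-O-alkylation (acetal protection); the hydroxyl para to bromine is less hindered and more nucleophilic than the one beside bromine, which is shielded and inductively deactivated, so with a slight deficit of the chloromethyl ether it should react preferentially. Bis-ether and unreacted 17 differ enough in polarity to be separated.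

Step 11
Reactants: 16 3-[8-(methoxymethoxy)-2,2-dimethyl-7-(3-methylbut-2-enyl)-2H-chromen-6-yl]propanoic acid; 18 2-bromo-5-(methoxymethoxy)phenol
Product: 19 2-bromo-5-(methoxymethoxy)phenyl 3-[8-(methoxymethoxy)-2,2-dimethyl-7-(3-methylbut-2-enyl)-2H-chromen-6-yl]propanoate
Conditions: DCC (1.1 equiv), DMAP (0.1 equiv), CH2Cl2, 0 °C to rt
Reagents that add atoms: none
Why: Steglich esterification; DCC activates 16 as the O-acylisourea and DMAP relays the acyl group to the hindered, weakly nucleophilic ortho-bromophenol. The neutral conditions spare both acetals.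

Step 12
Reactants: 19 2-bromo-5-(methoxymethoxy)phenyl 3-[8-(methoxymethoxy)-2,2-dimethyl-7-(3-methylbut-2-enyl)-2H-chromen-6-yl]propanoate
Product: 22 1-[2-hydroxy-4-(methoxymethoxy)phenyl]-3-[8-(methoxymethoxy)-2,2-dimethyl-7-(3-methylbut-2-enyl)-2H-chromen-6-yl]propan-1-one, via aryllithium 20 (not isolated), via lithium phenoxide 21 (not isolated)
Conditions: t-BuLi (2.05 equiv), THF/Et2O/pentane (4:1:1), −95 °C, 0.02 M; then −78 °C; NH4Cl (aq)
Reagents that add atoms: tert-butyllithium, [Li]C(C)(C)C (lithium of 20 and 21 only)
Why: t-BuLi attacks the bromine of 19 in an ate-type bromine–lithium exchange, which at −95 °C should be much faster than its addition to the ester carbonyl or removal of an α-proton; the second equivalent destroys the tert-butyl bromide that is formed. Aryllithium 20 holds its carbanionic carbon next to the ester oxygen, so it adds to its own carbonyl group through a four-centre transition structure and the C–O bond breaks; this anionic ortho-Fries (1,3 oxygen-to-carbon acyl) shift forms the C1'–C(=O) bond. The closest known reaction type is the halogen–metal-exchange-induced acyl migration of ortho-haloaryl esters, a Parham-type intramolecular acylation. No ring is closed and no stereocentre is formed. Regioselectivity is fixed by the bromine: the acyl group can only arrive at the carbon that carried it, ortho to O2' and para to the O4' acetal. The product is formed as lithium phenoxide 21, whose chelated, electron-rich ketone resists further organolithium attack, and high dilution keeps the acyl transfer intramolecular. The selectivity the step needs is exchange over enolisation, which the very low temperature, the fast exchange with t-BuLi and the short lifetime of 20 should secure; the acetals, the chromene and the prenyl group are inert under these conditions.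

Step 13
Reactants: 22 1-[2-hydroxy-4-(methoxymethoxy)phenyl]-3-[8-(methoxymethoxy)-2,2-dimethyl-7-(3-methylbut-2-enyl)-2H-chromen-6-yl]propan-1-one
Product: 23 1-(2,4-dihydroxyphenyl)-3-[8-hydroxy-2,2-dimethyl-7-(3-methylbut-2-enyl)-2H-chromen-6-yl]propan-1-one
Conditions: HCl (ca. 0.5 M, from conc. aq. HCl), MeOH, rt
Reagents that add atoms: none
Why: Acid-catalysed acetal exchange (methanolysis); each protonated methoxymethyl ether releases the phenol and the methoxymethyl cation is trapped by methanol. Dilute acid at room temperature is used so that the freed 8-OH does not add to the neighbouring prenyl group and the chromene is not solvolysed.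

## Compound list

1 | 3,4-dihydroxybenzaldehyde (protocatechualdehyde) | O=Cc1ccc(O)c(O)c1 | starting material
2 | 3-chloro-3-methylbut-1-yne | CC(C)(Cl)C#C | starting material
3 | 3-hydroxy-4-(2-methylbut-3-yn-2-yloxy)benzaldehyde | O=Cc1ccc(OC(C)(C)C#C)c(O)c1 | intermediate
4 | 3,4-dihydroxy-5-(3-methylbuta-1,2-dien-1-yl)benzaldehyde | O=Cc1cc(O)c(O)c(C=C=C(C)C)c1 | intermediate
5 | 8-hydroxy-2,2-dimethyl-2H-chromene-6-carbaldehyde | O=Cc1cc(O)c2OC(C)(C)C=Cc2c1 | intermediate
6 | 2,2-dimethyl-8-(2-methylbut-3-yn-2-yloxy)-2H-chromene-6-carbaldehyde | O=Cc1cc(OC(C)(C)C#C)c2OC(C)(C)C=Cc2c1 | intermediate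
7 | 2,2-dimethyl-8-(2-methylbut-3-en-2-yloxy)-2H-chromene-6-carbaldehyde | O=Cc1cc(OC(C)(C)C=C)c2OC(C)(C)C=Cc2c1 | intermediate
8 | 2,2-dimethyl-7-(3-methylbut-2-enyl)-8-oxo-7,8-dihydro-2H-chromene-6-carbaldehyde (racemic) | O=CC1=CC2=C(OC(C)(C)C=C2)C(=O)C1CC=C(C)C | intermediate
9 | 8-hydroxy-2,2-dimethyl-7-(3-methylbut-2-enyl)-2H-chromene-6-carbaldehyde | O=Cc1cc2C=CC(C)(C)Oc2c(O)c1CC=C(C)C | intermediate
10 | 8-(methoxymethoxy)-2,2-dimethyl-7-(3-methylbut-2-enyl)-2H-chromene-6-carbaldehyde | O=Cc1cc2C=CC(C)(C)Oc2c(OCOC)c1CC=C(C)C | intermediate
11 | triethyl phosphonoacetate | CCOC(=O)CP(=O)(OCC)OCC | starting material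
12 | sodium salt (carbanion) of triethyl phosphonoacetate | [Na+].CCOC(=O)[CH-]P(=O)(OCC)OCC | intermediate
13 | ethyl (E)-3-[8-(methoxymethoxy)-2,2-dimethyl-7-(3-methylbut-2-enyl)-2H-chromen-6-yl]prop-2-enoate | CCOC(=O)/C=C/c1cc2C=CC(C)(C)Oc2c(OCOC)c1CC=C(C)C | intermediate
14 | ethyl 3-[8-(methoxymethoxy)-2,2-dimethyl-7-(3-methylbut-2-enyl)-2H-chromen-6-yl]propanoate | CCOC(=O)CCc1cc2C=CC(C)(C)Oc2c(OCOC)c1CC=C(C)C | intermediate
15 | lithium 3-[8-(methoxymethoxy)-2,2-dimethyl-7-(3-methylbut-2-enyl)-2H-chromen-6-yl]propanoate | [Li+].[O-]C(=O)CCc1cc2C=CC(C)(C)Oc2c(OCOC)c1CC=C(C)C | intermediate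
16 | 3-[8-(methoxymethoxy)-2,2-dimethyl-7-(3-methylbut-2-enyl)-2H-chromen-6-yl]propanoic acid | OC(=O)CCc1cc2C=CC(C)(C)Oc2c(OCOC)c1CC=C(C)C | intermediate
17 | 4-bromoresorcinol (4-bromobenzene-1,3-diol) | Oc1ccc(Br)c(O)c1 | starting material
18 | 2-bromo-5-(methoxymethoxy)phenol | COCOc1ccc(Br)c(O)c1 | intermediate
19 | 2-bromo-5-(methoxymethoxy)phenyl 3-[8-(methoxymethoxy)-2,2-dimethyl-7-(3-methylbut-2-enyl)-2H-chromen-6-yl]propanoate | CC(C)=CCc1c(CCC(=O)Oc2cc(OCOC)ccc2Br)cc2C=CC(C)(C)Oc2c1OCOC | intermediate
20 | 2-lithio-5-(methoxymethoxy)phenyl 3-[8-(methoxymethoxy)-2,2-dimethyl-7-(3-methylbut-2-enyl)-2H-chromen-6-yl]propanoate | CC(C)=CCc1c(CCC(=O)Oc2cc(OCOC)ccc2[Li])cc2C=CC(C)(C)Oc2c1OCOC | intermediate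
21 | lithium 5-(methoxymethoxy)-2-{3-[8-(methoxymethoxy)-2,2-dimethyl-7-(3-methylbut-2-enyl)-2H-chromen-6-yl]propanoyl}phenolate | [Li+].CC(C)=CCc1c(CCC(=O)c2ccc(OCOC)cc2[O-])cc2C=CC(C)(C)Oc2c1OCOC | intermediate
22 | 1-[2-hydroxy-4-(methoxymethoxy)phenyl]-3-[8-(methoxymethoxy)-2,2-dimethyl-7-(3-methylbut-2-enyl)-2H-chromen-6-yl]propan-1-one | CC(C)=CCc1c(CCC(=O)c2ccc(OCOC)cc2O)cc2C=CC(C)(C)Oc2c1OCOC | intermediate
23 | 1-(2,4-dihydroxyphenyl)-3-[8-hydroxy-2,2-dimethyl-7-(3-methylbut-2-enyl)-2H-chromen-6-yl]propan-1-one | CC(C)=CCc1c(CCC(=O)c2ccc(O)cc2O)cc2C=CC(C)(C)Oc2c1O | target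

## Step count and least certain steps

Total step count: 13. Longest linear sequence: 12 steps (steps 1 to 9, 11, 12 and 13, from 1 to 23); step 10 is a one-step branch.

**Step 12 (key step).** The most likely failure is removal of an α-proton of the aryl ester, either by t-BuLi or by the aryllithium itself through a six-membered proton transfer, followed by expulsion of the phenoxide. Direct addition of the alkyllithium to the activated aryl ester and intermolecular acyl transfer are the other escapes. The fallback forms the same bond intermolecularly. It sets out from 16 and 17 and returns to the route at 23. Acid 16 is converted with 1,1'-carbonyldiimidazole and N,O-dimethylhydroxylamine hydrochloride into N-methoxy-N-methyl-3-[8-(methoxymethoxy)-2,2-dimethyl-7-(3-methylbut-2-enyl)-2H-chromen-6-yl]propanamide F1. Diol 17 is protected twice (NaH, MOMCl, DMF) to give 1-bromo-2,4-bis(methoxymethoxy)benzene F2. Bromine–lithium exchange of F2 with n-BuLi in THF at −78 °C and addition of F1 should give, through the chelated tetrahedral adduct, 1-[2,4-bis(methoxymethoxy)phenyl]-3-[8-(methoxymethoxy)-2,2-dimethyl-7-(3-methylbut-2-enyl)-2H-chromen-6-yl]propan-1-one F3. Dilute HCl in MeOH at room temperature then removes the three acetals to give 23.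

**Step 1.** Site selectivity may be lost and double alkylation may occur, because the sluggish tertiary electrophile has to react with the deactivated O4 phenoxide next to a free hydroxyl. Base-promoted addition of that neighbouring hydroxyl to the alkyne is a further risk. The fallback caps O3 first; it sets out from 1 and returns at 5. The dianion of 1 (NaH, 2.2 equiv, DMF, 0 °C) reacts with one equivalent of MOMCl at its more nucleophilic O3 to give 4-hydroxy-3-(methoxymethoxy)benzaldehyde F4. Alkylation with 2 under the conditions of step 3 gives 3-(methoxymethoxy)-4-(2-methylbut-3-yn-2-yloxy)benzaldehyde F5. Heating as in step 2 gives 8-(methoxymethoxy)-2,2-dimethyl-2H-chromene-6-carbaldehyde F6, and dilute HCl in MeOH frees 5.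

**Step 5.** Heterolysis of the tertiary allyl ether, with loss of the five-carbon unit as a diene and return to phenol 5, may compete with the sigmatropic shift into the crowded C7 position. Migration by way of C8a to C5 is the other escape. The fallback uses a primary allyl group that cannot ionise and adjusts it afterwards; it sets out from 5, replaces steps 3 to 5, and returns at 9. Allyl bromide and K2CO3 in DMF give 2,2-dimethyl-8-(prop-2-enyloxy)-2H-chromene-6-carbaldehyde F7. Heating in PhNEt2 at about 190 °C gives 8-hydroxy-2,2-dimethyl-7-(prop-2-enyl)-2H-chromene-6-carbaldehyde F8. Cross-metathesis with excess 2-methylbut-2-ene and the second-generation Grubbs catalyst, RuCl2(=CHPh)(SIMes)(PCy3), in CH2Cl2 then gives 9.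

**Step 10.** Acetalisation at the more acidic hydroxyl beside bromine and double acetalisation may give an isomer mixture that is hard to separate. The fallback relies on size and carries a silyl group to the end; it sets out from 17 and returns at 23. TIPSCl and imidazole in DMF silylate only the unhindered hydroxyl and give 2-bromo-5-[tri(propan-2-yl)silyloxy]phenol F9. Esterification with 16 as in step 11 gives 2-bromo-5-[tri(propan-2-yl)silyloxy]phenyl 3-[8-(methoxymethoxy)-2,2-dimethyl-7-(3-methylbut-2-enyl)-2H-chromen-6-yl]propanoate F10. The exchange and acyl shift of step 12 give 1-{2-hydroxy-4-[tri(propan-2-yl)silyloxy]phenyl}-3-[8-(methoxymethoxy)-2,2-dimethyl-7-(3-methylbut-2-enyl)-2H-chromen-6-yl]propan-1-one F11. Bu4NF in THF at 0 °C gives 1-(2,4-dihydroxyphenyl)-3-[8-(methoxymethoxy)-2,2-dimethyl-7-(3-methylbut-2-enyl)-2H-chromen-6-yl]propan-1-one F12, and dilute HCl in MeOH gives 23.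

**Step 13.** Once O8 is free, acid may promote cyclisation of the prenyl group onto it or solvolysis of the chromene before both acetals are gone. The fallback exchanges the protecting groups without protic acid and unmasks with fluoride; it sets out from 22 and returns at 23. Et3SiOTf and 2,2'-bipyridyl in CH2Cl2 at 0 °C convert the aryl methoxymethyl ethers into triethylsilyl ethers and silylate the 2'-hydroxyl as well. This gives 3-[2,2-dimethyl-7-(3-methylbut-2-enyl)-8-(triethylsilyloxy)-2H-chromen-6-yl]-1-[2,4-bis(triethylsilyloxy)phenyl]propan-1-one F13. Bu4NF buffered with AcOH in THF at 0 °C then gives 23.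

## Further compounds

F1 | step 12 | N-methoxy-N-methyl-3-[8-(methoxymethoxy)-2,2-dimethyl-7-(3-methylbut-2-enyl)-2H-chromen-6-yl]propanamide | CON(C)C(=O)CCc1cc2C=CC(C)(C)Oc2c(OCOC)c1CC=C(C)C
F2 | step 12 | 1-bromo-2,4-bis(methoxymethoxy)benzene | COCOc1ccc(Br)c(OCOC)c1
F3 | step 12 | 1-[2,4-bis(methoxymethoxy)phenyl]-3-[8-(methoxymethoxy)-2,2-dimethyl-7-(3-methylbut-2-enyl)-2H-chromen-6-yl]propan-1-one | CC(C)=CCc1c(CCC(=O)c2ccc(OCOC)cc2OCOC)cc2C=CC(C)(C)Oc2c1OCOC
F4 | step 1 | 4-hydroxy-3-(methoxymethoxy)benzaldehyde | O=Cc1ccc(O)c(OCOC)c1
F5 | step 1 | 3-(methoxymethoxy)-4-(2-methylbut-3-yn-2-yloxy)benzaldehyde | O=Cc1ccc(OC(C)(C)C#C)c(OCOC)c1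
F6 | step 1 | 8-(methoxymethoxy)-2,2-dimethyl-2H-chromene-6-carbaldehyde | O=Cc1cc(OCOC)c2OC(C)(C)C=Cc2c1
F7 | step 5 | 2,2-dimethyl-8-(prop-2-enyloxy)-2H-chromene-6-carbaldehyde | O=Cc1cc(OCC=C)c2OC(C)(C)C=Cc2c1
F8 | step 5 | 8-hydroxy-2,2-dimethyl-7-(prop-2-enyl)-2H-chromene-6-carbaldehyde | O=Cc1cc2C=CC(C)(C)Oc2c(O)c1CC=C
F9 | step 10 | 2-bromo-5-[tri(propan-2-yl)silyloxy]phenol | CC(C)[Si](Oc1ccc(Br)c(O)c1)(C(C)C)C(C)C
F10 | step 10 | 2-bromo-5-[tri(propan-2-yl)silyloxy]phenyl 3-[8-(methoxymethoxy)-2,2-dimethyl-7-(3-methylbut-2-enyl)-2H-chromen-6-yl]propanoate | CC(C)=CCc1c(CCC(=O)Oc2cc(O[Si](C(C)C)(C(C)C)C(C)C)ccc2Br)cc2C=CC(C)(C)Oc2c1OCOC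
F11 | step 10 | 1-{2-hydroxy-4-[tri(propan-2-yl)silyloxy]phenyl}-3-[8-(methoxymethoxy)-2,2-dimethyl-7-(3-methylbut-2-enyl)-2H-chromen-6-yl]propan-1-one | CC(C)=CCc1c(CCC(=O)c2ccc(O[Si](C(C)C)(C(C)C)C(C)C)cc2O)cc2C=CC(C)(C)Oc2c1OCOC
F12 | step 10 | 1-(2,4-dihydroxyphenyl)-3-[8-(methoxymethoxy)-2,2-dimethyl-7-(3-methylbut-2-enyl)-2H-chromen-6-yl]propan-1-one | CC(C)=CCc1c(CCC(=O)c2ccc(O)cc2O)cc2C=CC(C)(C)Oc2c1OCOC
F13 | step 13 | 3-[2,2-dimethyl-7-(3-methylbut-2-enyl)-8-(triethylsilyloxy)-2H-chromen-6-yl]-1-[2,4-bis(triethylsilyloxy)phenyl]propan-1-one | CC(C)=CCc1c(CCC(=O)c2ccc(O[Si](CC)(CC)CC)cc2O[Si](CC)(CC)CC)cc2C=CC(C)(C)Oc2c1O[Si](CC)(CC)CC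
A1 | alternative 1 | 3-[8-(tert-butyldimethylsilyloxy)-2,2-dimethyl-7-(3-methylbut-2-enyl)-2H-chromen-6-yl]-1-(2,4-dihydroxyphenyl)propan-1-one | CC(C)=CCc1c(CCC(=O)c2ccc(O)cc2O)cc2C=CC(C)(C)Oc2c1O[Si](C)(C)C(C)(C)C
A2 | alternative 1 | 5-[8-(tert-butyldimethylsilyloxy)-2,2-dimethyl-7-(3-methylbut-2-enyl)-2H-chromen-6-yl]pent-1-yn-3-one | CC(C)=CCc1c(CCC(=O)C#C)cc2C=CC(C)(C)Oc2c1O[Si](C)(C)C(C)(C)C
A3 | alternative 1 | 1-methoxy-1,3-bis(trimethylsilyloxy)buta-1,3-diene | COC(O[Si](C)(C)C)=CC(=C)O[Si](C)(C)C
A4 | alternative 2 | 3-[8-(tert-butyldimethylsilyloxy)-2,2-dimethyl-7-(3-methylbut-2-enyl)-2H-chromen-6-yl]-1-[4-(tert-butyldimethylsilyloxy)-2-hydroxyphenyl]propan-1-one | CC(C)=CCc1c(CCC(=O)c2ccc(O[Si](C)(C)C(C)(C)C)cc2O)cc2C=CC(C)(C)Oc2c1O[Si](C)(C)C(C)(C)C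
A5 | alternative 2 | tert-butyl{[6-ethenyl-2,2-dimethyl-7-(3-methylbut-2-enyl)-2H-chromen-8-yl]oxy}dimethylsilane | CC(C)=CCc1c(C=C)cc2C=CC(C)(C)Oc2c1O[Si](C)(C)C(C)(C)C
A6 | alternative 2 | 4-(tert-butyldimethylsilyloxy)-2-hydroxybenzaldehyde | O=Cc1ccc(O[Si](C)(C)C(C)(C)C)cc1O
A7 | alternative 3 | 1-[2,4-bis(methoxymethoxy)phenyl]-3-[8-hydroxy-2,2-dimethyl-7-(3-methylbut-2-enyl)-2H-chromen-6-yl]propan-1-one | CC(C)=CCc1c(CCC(=O)c2ccc(OCOC)cc2OCOC)cc2C=CC(C)(C)Oc2c1O
A8 | alternative 3 | 1-[2,4-bis(methoxymethoxy)phenyl]-3-[2,2-dimethyl-8-(2-methylbut-3-en-2-yloxy)-2H-chromen-6-yl]propan-1-one | C=CC(C)(C)Oc1cc(CCC(=O)c2ccc(OCOC)cc2OCOC)cc2C=CC(C)(C)Oc12
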